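Ring A is the methoxy/2-oxoheptyl benzene ring, ring B the one fused to the spiroketal lactone. The seven-membered dioxepinone ring is cut on both sides of its O–C(=O) unit: ester oxygen to ring B, carbonyl carbon to ring A. What falls out is carbon dioxide, and both aryl carbons sit ortho to the diaryl ether oxygen, which the key step exploits. In one flask, copper/diethylzinc carboxylation of a ring A C–I bond with CO2 gives a carboxylate that closes onto a ring B C–Br bond by Ullmann O-arylation. The precursor is an iodo/bromo diaryl ether carrying the finished spiroketal lactone, phenol benzylated, ketone masked as a dioxolane.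

Key step: step 13

Assumption: (R)-6-methyltetrahydro-2H-pyran-2-one and 1,3-difluoro-5-methoxy-2-nitrobenzene are taken as catalogue compounds; the spiro centre of the target is the thermodynamically preferred epimer (lactone oxygen axial on the tetrahydropyran chair, methyl equatorial), so it can be set by acid equilibration.

Step 1
Reactants: 1 ethyl 2-hydroxy-6-methylbenzoate
Product: 3 ethyl 3,6-dihydroxy-2-methylbenzoate, via potassium aryl sulfate 2 (not isolated)
Conditions: K2S2O8, aq. KOH, 0 °C to rt; then aq. HCl, 80 °C
Reagents that add atoms: potassium peroxodisulfate, [K+].[K+].[O-]S(=O)(=O)OOS(=O)(=O)[O-]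
Why: Elbs persulfate oxidation: the phenoxide attacks a peroxide oxygen through its free para carbon to give aryl sulfate 2, whose acid hydrolysis frees the hydroquinone, while the di-ortho-substituted ethyl ester should resist saponification in cold alkali.

Step 2
Reactants: 3 ethyl 3,6-dihydroxy-2-methylbenzoate
Product: 4 ethyl 3-(allyloxy)-6-hydroxy-2-methylbenzoate
Conditions: allyl bromide (1.05 equiv), K2CO3, acetone, reflux
Reagents that add atoms: allyl bromide, C=CCBr
Why: Williamson etherification that should take only the 3-hydroxyl, because the 6-hydroxyl is held in a hydrogen bond to the ester carbonyl and is the weaker nucleophile under carbonate conditions.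

Step 3
Reactants: 4 ethyl 3-(allyloxy)-6-hydroxy-2-methylbenzoate
Product: 5 ethyl 3-(allyloxy)-6-(benzyloxy)-2-methylbenzoate
Conditions: BnBr, K2CO3, Bu4NI (cat.), DMF, 60 °C
Reagents that add atoms: benzyl bromide, BrCc1ccccc1
Why: Williamson etherification of the remaining chelated phenol under more forcing conditions, giving a benzyl ether that survives base, acid and Pd(0) and is removed only at the end.

Step 4
Reactants: 5 ethyl 3-(allyloxy)-6-(benzyloxy)-2-methylbenzoate; 6 (R)-6-methyltetrahydro-2H-pyran-2-one
Product: 8 (3S,6'R)-5-(allyloxy)-8-(benzyloxy)-6'-methyl-3',4',5',6'-tetrahydrospiro[isochromane-3,2'-pyran]-1-one, via hydroxy keto ester 7 (not isolated)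
Conditions: LDA, THF, −78 °C; then 6, −78 to −40 °C; AcOH; then p-TsOH·H2O (cat.), toluene, 60 °C
Reagents that add atoms: none
Why: Lateral lithiation of the ortho-toluate and Claisen-type acylation by the lactone give hydroxy ketone 7, which acid converts to the spiro acyl ketal by hemiketalisation and lactonisation onto the ethyl ester; C-6' comes from the (R)-lactone and spiro carbon C-3 is set under thermodynamic control (lactone oxygen axial by the anomeric effect, methyl equatorial), which is the 3S epimer.

Step 5
Reactants: 8 (3S,6'R)-5-(allyloxy)-8-(benzyloxy)-6'-methyl-3',4',5',6'-tetrahydrospiro[isochromane-3,2'-pyran]-1-one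
Product: 9 (3S,6'R)-8-(benzyloxy)-5-hydroxy-6'-methyl-3',4',5',6'-tetrahydrospiro[isochromane-3,2'-pyran]-1-one
Conditions: Pd(PPh3)4 (cat.), morpholine, THF, rt
Reagents that add atoms: none
Why: Tsuji–Trost deallylation: Pd(0) ionises the allyl aryl ether and morpholine traps the π-allyl complex, under neutral conditions that leave the benzyl ether and the acid-sensitive acyl ketal untouched.

Step 6
Reactants: 9 (3S,6'R)-8-(benzyloxy)-5-hydroxy-6'-methyl-3',4',5',6'-tetrahydrospiro[isochromane-3,2'-pyran]-1-one
Product: 10 (3S,6'R)-8-(benzyloxy)-6-bromo-5-hydroxy-6'-methyl-3',4',5',6'-tetrahydrospiro[isochromane-3,2'-pyran]-1-one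
Conditions: NBS (1.0 equiv), MeCN, 0 °C
Reagents that add atoms: N-bromosuccinimide, O=C1CCC(=O)N1Br
Why: Electrophilic aromatic bromination directed by the free 5-hydroxyl to C-6, its only open ortho position (the other is ring-fusion carbon C-4a and the para position carries the benzyloxy group), so the halogen lands on the ring B carbon next to the future ether oxygen.

Step 7
Reactants: 11 1,3-difluoro-5-methoxy-2-nitrobenzene; 12 methyl 3-oxooctanoate
Product: 13 methyl 2-(3-fluoro-5-methoxy-2-nitrophenyl)-3-oxooctanoate
Conditions: K2CO3, DMF, 50 °C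
Reagents that add atoms: none
Why: Nucleophilic aromatic substitution (addition–elimination) of one of the two equivalent fluorides ortho to the nitro group by the β-keto ester enolate; the enolate of the product deactivates the ring and should stop a second substitution.

Step 8
Reactants: 13 methyl 2-(3-fluoro-5-methoxy-2-nitrophenyl)-3-oxooctanoate
Product: 15 1-(3-fluoro-5-methoxy-2-nitrophenyl)heptan-2-one, via β-keto acid 14 (not isolated)
Conditions: AcOH, 6 M aq. HCl, 100 °C
Reagents that add atoms: none
Why: Acid hydrolysis of the methyl ester and decarboxylation of β-keto acid 14 (ketonic cleavage of a β-keto ester), conditions under which the aryl fluoride and the nitro group are inert.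

Step 9
Reactants: 15 1-(3-fluoro-5-methoxy-2-nitrophenyl)heptan-2-one
Product: 16 2-[(3-fluoro-5-methoxy-2-nitrophenyl)methyl]-2-pentyl-1,3-dioxolane
Conditions: ethylene glycol, p-TsOH·H2O (cat.), toluene, reflux (Dean–Stark)
Reagents that add atoms: ethylene glycol, OCCO
Why: Acid-catalysed ketalisation with azeotropic removal of water; the dioxolane keeps the ketone from cyclising onto the later aniline (indole formation) and from enolising in the key step.

Step 10
Reactants: 10 (3S,6'R)-8-(benzyloxy)-6-bromo-5-hydroxy-6'-methyl-3',4',5',6'-tetrahydrospiro[isochromane-3,2'-pyran]-1-one; 16 2-[(3-fluoro-5-methoxy-2-nitrophenyl)methyl]-2-pentyl-1,3-dioxolane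
Product: 17 (3S,6'R)-8-(benzyloxy)-6-bromo-5-{5-methoxy-2-nitro-3-[(2-pentyl-1,3-dioxolan-2-yl)methyl]phenoxy}-6'-methyl-3',4',5',6'-tetrahydrospiro[isochromane-3,2'-pyran]-1-one
Conditions: Cs2CO3, DMSO, 90 °C
Reagents that add atoms: none
Why: Nucleophilic aromatic substitution of the fluoride ortho to the nitro group by the caesium phenoxide of 10, which forms the diaryl ether without touching the aryl bromide and places the nitro group on the ring A carbon that will later carry the carbonyl.

Step 11
Reactants: 17 nitro diaryl ether (as named in step 10)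
Product: 18 (3S,6'R)-5-{2-amino-5-methoxy-3-[(2-pentyl-1,3-dioxolan-2-yl)methyl]phenoxy}-8-(benzyloxy)-6-bromo-6'-methyl-3',4',5',6'-tetrahydrospiro[isochromane-3,2'-pyran]-1-one
Conditions: H2 (1 atm), Pt/C (sulfided, cat.), EtOAc, rt
Reagents that add atoms: none
Why: Chemoselective catalytic hydrogenation of the nitro group on sulfided platinum, a catalyst that should spare the aryl bromide and the benzyl ether.

Step 12
Reactants: 18 amino diaryl ether (as named in step 11)
Product: 20 (3S,6'R)-8-(benzyloxy)-6-bromo-5-{2-iodo-5-methoxy-3-[(2-pentyl-1,3-dioxolan-2-yl)methyl]phenoxy}-6'-methyl-3',4',5',6'-tetrahydrospiro[isochromane-3,2'-pyran]-1-one, via diazonium tetrafluoroborate 19 (not isolated)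
Conditions: NOBF4, MeCN, −30 °C; then KI, −30 °C to rt
Reagents that add atoms: potassium iodide, [K+].[I-]
Why: Aprotic diazotisation with the nitrosonium salt and Sandmeyer-type iododediazoniation (electron transfer from iodide, then radical recombination), which avoids aqueous acid for the sake of the dioxolane; Pschorr-type ring closure is disfavoured because both ring B positions ortho to the ether oxygen are substituted.

Step 13
Reactants: 20 iodo/bromo diaryl ether (as named in step 12)
Product: 22 protected depsidone (the target with its phenol as benzyl ether and its side-chain ketone as ethylene ketal; 3S,6'R in the spiro unit), via ethylzinc carboxylate 21 (not isolated)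
Conditions: CuI (10 mol%), TMEDA (20 mol%), Et2Zn (1.5 equiv), CO2 (1 atm), DMSO, 50 °C; then 1,10-phenanthroline (20 mol%), 110 °C
Reagents that add atoms: carbon dioxide, O=C=O
Why: Proposed new method: Cu(I)/Et2Zn converts the ring A C–I bond into an aryl-zinc/copper species that inserts CO2 to give the ortho-aryloxy benzoate 21 (new C–C bond), and on heating the same copper, now as its carboxylate, adds oxidatively into the neighbouring ring B C–Br bond and eliminates reductively with C–O bond formation (new O–C bond); the closest known reaction types are the copper-catalysed carboxylation of aryl iodides with CO2/Et2Zn and the intramolecular Ullmann-type O-arylation of carboxylates to benzo-fused lactones, which have not been merged in one flask on a dihalo diaryl ether. The seven-membered 1,4-dioxepin-5-one ring closes by intramolecular C(aryl)–O bond formation, the carboxylate oxygen being held in reach of the bromide by the diaryl ether. No stereocentre is formed and the acyl spiroketal sees no protic acid. The step needs iodide-over-bromide selectivity in the metalation, secured by the choice of halogens, and CO2 capture faster than C–C coupling to a dibenzofuran, secured by the CO2 atmosphere and the low temperature of the first stage. Regiochemistry is fixed because the two halogens sit on the only carbons ortho to the ether oxygen that are to be joined, and the benzyl ether and dioxolane remove the acidic phenol and the enolisable ketone that would consume Et2Zn or open the new aryl ester.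

Step 14
Reactants: 22 protected depsidone
Product: 24 target depsidone CNP0301127.1 (3S,6'R in the spiro unit), via debenzylated ketal 23 (not isolated)
Conditions: H2 (1 atm), Pd/C (cat.), EtOAc, rt; filter; then PPTS (cat.), acetone/H2O, 45 °C
Reagents that add atoms: water, O
Why: Hydrogenolysis of the benzyl ether followed by mild acid-catalysed hydrolysis of the dioxolane; the spiro centre is already the thermodynamic epimer, and the mild buffer should avoid enol-lactonisation of the freed ketone onto the aryl ester.

Compound list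
1 | ethyl 2-hydroxy-6-methylbenzoate | CCOC(=O)c1c(C)cccc1O | starting material
2 | potassium 3-(ethoxycarbonyl)-4-hydroxy-2-methylphenyl sulfate | CCOC(=O)c1c(C)c(OS(=O)(=O)[O-])ccc1O.[K+] | intermediate
3 | ethyl 3,6-dihydroxy-2-methylbenzoate | CCOC(=O)c1c(C)c(O)ccc1O | intermediate
4 | ethyl 3-(allyloxy)-6-hydroxy-2-methylbenzoate | CCOC(=O)c1c(C)c(OCC=C)ccc1O | intermediate
5 | ethyl 3-(allyloxy)-6-(benzyloxy)-2-methylbenzoate | CCOC(=O)c1c(C)c(OCC=C)ccc1OCc1ccccc1 | intermediate
6 | (R)-6-methyltetrahydro-2H-pyran-2-one | C[C@@H]1CCCC(=O)O1 | starting material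
7 | ethyl 3-(allyloxy)-6-(benzyloxy)-2-[(6R)-6-hydroxy-2-oxoheptyl]benzoate | CCOC(=O)c1c(CC(=O)CCC[C@@H](C)O)c(OCC=C)ccc1OCc1ccccc1 | intermediate
8 | (3S,6'R)-5-(allyloxy)-8-(benzyloxy)-6'-methyl-3',4',5',6'-tetrahydrospiro[isochromane-3,2'-pyran]-1-one | C=CCOc1ccc(OCc2ccccc2)c2c1C[C@]1(CCC[C@@H](C)O1)OC2=O | intermediate
9 | (3S,6'R)-8-(benzyloxy)-5-hydroxy-6'-methyl-3',4',5',6'-tetrahydrospiro[isochromane-3,2'-pyran]-1-one | Oc1ccc(OCc2ccccc2)c2c1C[C@]1(CCC[C@@H](C)O1)OC2=O | intermediate
10 | (3S,6'R)-8-(benzyloxy)-6-bromo-5-hydroxy-6'-methyl-3',4',5',6'-tetrahydrospiro[isochromane-3,2'-pyran]-1-one | Oc1c(Br)cc(OCc2ccccc2)c2c1C[C@]1(CCC[C@@H](C)O1)OC2=O | intermediate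
11 | 1,3-difluoro-5-methoxy-2-nitrobenzene | COc1cc(F)c([N+](=O)[O-])c(F)c1 | starting material
12 | methyl 3-oxooctanoate | CCCCCC(=O)CC(=O)OC | starting material
13 | methyl 2-(3-fluoro-5-methoxy-2-nitrophenyl)-3-oxooctanoate | CCCCCC(=O)C(C(=O)OC)c1cc(OC)cc(F)c1[N+](=O)[O-] | intermediate
14 | 2-(3-fluoro-5-methoxy-2-nitrophenyl)-3-oxooctanoic acid | CCCCCC(=O)C(C(=O)O)c1cc(OC)cc(F)c1[N+](=O)[O-] | intermediate
15 | 1-(3-fluoro-5-methoxy-2-nitrophenyl)heptan-2-one | CCCCCC(=O)Cc1cc(OC)cc(F)c1[N+](=O)[O-] | intermediate
16 | 2-[(3-fluoro-5-methoxy-2-nitrophenyl)methyl]-2-pentyl-1,3-dioxolane | CCCCCC1(Cc2cc(OC)cc(F)c2[N+](=O)[O-])OCCO1 | intermediate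
17 | (3S,6'R)-8-(benzyloxy)-6-bromo-5-{5-methoxy-2-nitro-3-[(2-pentyl-1,3-dioxolan-2-yl)methyl]phenoxy}-6'-methyl-3',4',5',6'-tetrahydrospiro[isochromane-3,2'-pyran]-1-one | CCCCCC1(Cc2cc(OC)cc(Oc3c(Br)cc(OCc4ccccc4)c4c3C[C@]3(CCC[C@@H](C)O3)OC4=O)c2[N+](=O)[O-])OCCO1 | intermediate
18 | (3S,6'R)-5-{2-amino-5-methoxy-3-[(2-pentyl-1,3-dioxolan-2-yl)methyl]phenoxy}-8-(benzyloxy)-6-bromo-6'-methyl-3',4',5',6'-tetrahydrospiro[isochromane-3,2'-pyran]-1-one | CCCCCC1(Cc2cc(OC)cc(Oc3c(Br)cc(OCc4ccccc4)c4c3C[C@]3(CCC[C@@H](C)O3)OC4=O)c2N)OCCO1 | intermediate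
19 | arenediazonium tetrafluoroborate of 18 (N2+ in place of NH2) | CCCCCC1(Cc2cc(OC)cc(Oc3c(Br)cc(OCc4ccccc4)c4c3C[C@]3(CCC[C@@H](C)O3)OC4=O)c2[N+]#N)OCCO1.F[B-](F)(F)F | intermediate
20 | (3S,6'R)-8-(benzyloxy)-6-bromo-5-{2-iodo-5-methoxy-3-[(2-pentyl-1,3-dioxolan-2-yl)methyl]phenoxy}-6'-methyl-3',4',5',6'-tetrahydrospiro[isochromane-3,2'-pyran]-1-one | CCCCCC1(Cc2cc(OC)cc(Oc3c(Br)cc(OCc4ccccc4)c4c3C[C@]3(CCC[C@@H](C)O3)OC4=O)c2I)OCCO1 | intermediate
21 | ethylzinc carboxylate of 20 (CO2ZnEt in place of I) | CCCCCC1(Cc2cc(OC)cc(Oc3c(Br)cc(OCc4ccccc4)c4c3C[C@]3(CCC[C@@H](C)O3)OC4=O)c2C(=O)O[Zn]CC)OCCO1 | intermediate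
22 | protected depsidone: target with the phenol as benzyl ether and the side-chain ketone as ethylene ketal, (3S,6'R) spiro unit | CCCCCC1(Cc2cc(OC)cc3c2C(=O)Oc2cc(OCc4ccccc4)c4c(c2O3)C[C@]2(CCC[C@@H](C)O2)OC4=O)OCCO1 | intermediate
23 | debenzylated depsidone ethylene ketal, (3S,6'R) spiro unit | CCCCCC1(Cc2cc(OC)cc3c2C(=O)Oc2cc(O)c4c(c2O3)C[C@]2(CCC[C@@H](C)O2)OC4=O)OCCO1 | intermediate
24 | CNP0301127.1: depsidone with 2-oxoheptyl and methoxy on ring A, free phenol and (3S,6'R)-6'-methyl spiro[isochromanone-3,2'-tetrahydropyran] on ring B | CCCCCC(=O)Cc1cc(OC)cc2c1C(=O)Oc1cc(O)c3c(c1O2)C[C@]1(CCC[C@@H](C)O1)OC3=O | target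

Total step count: 14. Longest linear sequence: 11 steps (steps 1–6 and 10–14); steps 7–9 build the second branch.

Steps most likely to fail

Step 13 (Proposed new method). What may go wrong: protonation of the aryl-zinc/copper intermediate before CO2 capture (loss of iodine without carboxylation), intramolecular C–C coupling of that intermediate with the bromide to a dibenzofuran, or a stalled C–O coupling at the hindered bromide once the zinc carboxylate has formed. The fallback uses known chemistry and runs from 20 back to 22. Iodine–magnesium exchange with i-PrMgCl·LiCl in THF at −20 °C, selective for the iodide and tolerated by the hindered lactone and the bromide, followed by a CO2 quench should give the free 2-aryloxybenzoic acid F1, which is isolated. In a separate operation the acid is cyclised with Cs2CO3 and copper(I) thiophene-2-carboxylate in DMF at 110 °C (intramolecular Ullmann O-arylation of a carboxylate), which returns protected depsidone 22.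

Step 12. What may go wrong: loss of nitrogen from the hindered diazonium ion before iodide arrives, with capture of the aryl cation or radical by the neighbouring dioxolane oxygen or by ring B, and partial ketal cleavage by the acid that accompanies diazotisation. The fallback runs from 18 back to 20. Diazonium salt 19 is generated as before and trapped at once at −30 °C with diethylamine/K2CO3 as the stable 1-aryl-3,3-diethyltriazene F2, which is purified. Heating F2 with iodomethane at 100 °C in a sealed tube alkylates the triazene and releases the diazonium/iodide pair in a neutral, water-free medium, which should give iodide 20.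

Step 4. What may go wrong: the benzylic anion acts as a base towards the lactone (enolisation, recovered toluate), adds twice, or condenses with the ester of a second toluate molecule; on the acid side, enol-lactonisation to an isocoumarin that takes up the side-chain hydroxyl only slowly. The fallback runs from 5 and 6 back to 8. Lactone 6 is opened with MeNH(OMe)·HCl/Me3Al to the (R)-hydroxy Weinreb amide F3 and silylated (TBSCl, imidazole) to the silyl ether F4. Lithiated 5 is acylated with F4 at −78 °C, where the chelated tetrahedral intermediate prevents over-addition, to give the silyl-protected keto ester F5. p-TsOH·H2O in methanol/toluene at 50 °C then removes the silyl group and closes the spiro acyl ketal under the same thermodynamic control, returning 8.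

Further compounds
F1 | step 13 | 2-{[(3S,6'R)-8-(benzyloxy)-6-bromo-6'-methyl-1-oxo-3',4',5',6'-tetrahydrospiro[isochromane-3,2'-pyran]-5-yl]oxy}-4-methoxy-6-[(2-pentyl-1,3-dioxolan-2-yl)methyl]benzoic acid | CCCCCC1(Cc2cc(OC)cc(Oc3c(Br)cc(OCc4ccccc4)c4c3C[C@]3(CCC[C@@H](C)O3)OC4=O)c2C(=O)O)OCCO1
F2 | step 12 | 1-aryl-3,3-diethyltriazene of 18 (N=N–NEt2 in place of NH2) | CCCCCC1(Cc2cc(OC)cc(Oc3c(Br)cc(OCc4ccccc4)c4c3C[C@]3(CCC[C@@H](C)O3)OC4=O)c2N=NN(CC)CC)OCCO1
F3 | step 4 | (R)-5-hydroxy-N-methoxy-N-methylhexanamide | C[C@@H](O)CCCC(=O)N(C)OC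
F4 | step 4 | (R)-5-[(tert-butyldimethylsilyl)oxy]-N-methoxy-N-methylhexanamide | C[C@@H](O[Si](C)(C)C(C)(C)C)CCCC(=O)N(C)OC
F5 | step 4 | ethyl 3-(allyloxy)-6-(benzyloxy)-2-{(6R)-6-[(tert-butyldimethylsilyl)oxy]-2-oxoheptyl}benzoate | CCOC(=O)c1c(CC(=O)CCC[C@@H](C)O[Si](C)(C)C(C)(C)C)c(OCC=C)ccc1OCc1ccccc1
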